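**Assumptions**
- The quinidine-derived squaramide is assumed to give the (2S) flavanone by analogy with cinchona-catalysed oxa-Michael cyclisations of 2'-hydroxychalcones. If (2R) results, use the quinine-derived pseudoenantiomer.
- Ynone **4** is unstable and is used crude, as a THF solution, straight after Step 7.
- Prenyl bromide and 5-bromo-2-methylpent-2-ene are commercial.

## Retrosynthetic overview
1. Glabrol (**1**) comes from mild MOM removal on 4'-O-MOM glabrol (**2**).
2. Key disconnection: **2** forms in one flask from β-ketoester **3** and terminal ynone **4**. A base-mediated Michael/Claisen-type benzannulation builds ring A, which already carries the 7-OH and 8-prenyl groups. A catalyst-controlled 6-endo oxa-Michael of the 2'-OH onto the enone then builds ring C and sets C2.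
3. Ring order: ring A (benzene) first, then ring C (pyranone), in the same flask. Ring B carries its prenyl group from the start.
4. **3** comes from 4-hydroxybenzaldehyde by C-prenylation, MOM protection, Doebner condensation and Masamune-type chain extension. **4** comes from 5-bromo-2-methylpent-2-ene by formylation, ethynylation and oxidation.

## Route

**Step 1**
Reactants: 5 (4-hydroxybenzaldehyde), 6 (prenyl bromide)
Product: 7 (4-hydroxy-3-(3-methylbut-2-en-1-yl)benzaldehyde)
Conditions: 6 (1.1 equiv), NaOH (1.0 equiv), H2O, 25 °C, 24 h
Reagents that add atoms: prenyl bromide (6), CC(C)=CCBr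
Why: In water the phenoxide oxygen is strongly hydrogen-bonded, so alkylation occurs at the ortho carbon (SN2 at the primary carbon, giving the normal prenyl group, not the SN2' product). This is a phenoxide ortho-C-alkylation, and no stereocentre forms.

**Step 2**
Reactants: 7, 8 (chloromethyl methyl ether)
Product: 9 (4-(methoxymethoxy)-3-prenylbenzaldehyde)
Conditions: 8 (1.3 equiv), iPr2NEt, CH2Cl2, 0 → 25 °C, 3 h
Reagents that add atoms: MOMCl (8), COCCl
Why: Standard phenol O-alkylation to the MOM acetal masks the ring-B OH. The free phenol would otherwise be acylated by CDI in Step 4, and its phenoxide would consume base and deactivate the enone in Step 8.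

**Step 3**
Reactants: 9, 10 (malonic acid)
Product: 11 ((E)-3-[4-(methoxymethoxy)-3-prenylphenyl]acrylic acid)
Conditions: 10 (2 equiv), pyridine, piperidine (cat.), 90 °C, 4 h
Reagents that add atoms: malonic acid (10), OC(=O)CC(=O)O
Why: Doebner–Knoevenagel condensation with decarboxylation gives the (E)-cinnamic acid; the MOM ether is stable to pyridine and piperidine.

**Step 4**
Reactants: 11, 12 (CDI), 13 (potassium ethyl malonate)
Product: 3 (ethyl (E)-5-[4-(methoxymethoxy)-3-prenylphenyl]-3-oxopent-4-enoate)
Conditions: (i) 12 (1.2 equiv), THF, 25 °C, 2 h; (ii) 13 (2 equiv), MgCl2, Et3N, THF, 25 → 50 °C, 12 h; then aqueous citric acid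
Reagents that add atoms: potassium ethyl malonate (13), CCOC(=O)CC(=O)[O-].[K+]
Why: The acyl imidazolide is C-acylated by the magnesium malonate, which then decarboxylates (Masamune–Rathke β-ketoester synthesis); the (E)-styryl group and the MOM ether are retained under the mild citric acid work-up.

**Step 5**
Reactants: 14 (5-bromo-2-methylpent-2-ene), 15 (DMF)
Product: 16 (5-methylhex-4-enal)
Conditions: (i) Mg, THF, 25 → 40 °C; (ii) 15 (1.5 equiv), 0 °C, then aqueous NH4Cl
Reagents that add atoms: DMF (15), CN(C)C=O
Why: Bouveault formylation of the homoallylic Grignard reagent adds the CHO carbon; the trisubstituted alkene is untouched.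

**Step 6**
Reactants: 16, 17 (ethynylmagnesium bromide)
Product: 18 (7-methyloct-6-en-1-yn-3-ol)
Conditions: 17 (1.3 equiv, 0.5 M in THF), THF, 0 → 25 °C, 2 h
Reagents that add atoms: ethynylmagnesium bromide (17), C#C[Mg]Br
Why: 1,2-Addition of the alkynyl Grignard to the aliphatic aldehyde gives the racemic propargylic alcohol; this stereocentre is destroyed in the next step.

**Step 7**
Reactants: 18
Product: 4 (7-methyloct-6-en-1-yn-3-one)
Conditions: activated MnO2 (15 equiv), CH2Cl2, 25 °C, 3 h; filter, swap solvent to THF and use crude
Reagents that add atoms: none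
Why: MnO2 oxidises the propargylic alcohol selectively and leaves the trisubstituted alkene alone.

**Step 8 (key step: rings A and C, one flask)**
Reactants: 3, 4
Product: 2 ((2S)-7-hydroxy-2-[4-(methoxymethoxy)-3-prenylphenyl]-8-prenyl-2,3-dihydro-4H-chromen-4-one), via the in-situ chalcone 19
Conditions: (i) 3, t-BuOK (2.2 equiv), THF, −78 °C, 20 min; add 4 (1.1 equiv), −78 → 50 °C, 14 h. (ii) Same flask: cool to 25 °C, AcOH (2.2 equiv, just enough to neutralise the base), dilute with PhMe, then add quinidine-derived bifunctional squaramide (10 mol %), 25 °C, 96 h.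
Reagents that add atoms: none (atoms balance: 3 + 4 → 19 + EtOH; 19 → 2 is an isomerisation)
Why: Proposed new method: The stabilised enolate of 3 adds to the terminal carbon of ynone 4, and protonation gives the Z-enone, which places the ynone ketone cis to the β-ketoester carbon. The ynone α'-carbon (the future C8, bearing CH2CH=CMe2, which becomes the prenyl group) then closes onto the ester carbon, the future C8a. Loss of EtO⁻ and enolisation aromatise the ring to give 2',4'-dihydroxy-3'-prenylchalcone 19 (ring A) as its phenoxide. Closure onto the cinnamoyl ketone (aldol mode) is the competing path. Under anhydrous alkoxide the tertiary aldolate should revert by retro-aldol, whereas ester closure is followed by irreversible aromatisation, so heating should funnel material to 19. Neutralisation and the chiral tertiary-amine/squaramide catalyst then promote 6-endo oxa-Michael addition of the 2'-OH onto the cinnamoyl enone (ring C). The catalyst controls the enone face and sets C2 as (S). The closest known chemistry is Michael–Claisen annulation of malonate with mesityl oxide (dimedone synthesis) and ynone/1,3-dicarbonyl [3+3] benzannulations, followed by cinchona-catalysed cyclisation of 2'-hydroxychalcones to flavanones.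

**Step 9**
Reactants: 2
Product: 1 (glabrol)
Conditions: TMSOTf (3 equiv), 2,2'-bipyridyl (4 equiv), MeCN, 0 → 25 °C, 4 h; then H2O
Reagents that add atoms: none
Why: TMSOTf/2,2'-bipyridyl cleaves aryl MOM ethers under non-basic, buffered conditions, so the prenyl alkenes and the C2 stereocentre survive; the 7-OH is only transiently silylated and is released on aqueous work-up.

## Compound list
| No. | Name | SMILES | Role |
|---|---|---|---|
| 1 | (2S)-glabrol | CC(C)=CCc1cc([C@@H]2CC(=O)c3ccc(O)c(CC=C(C)C)c3O2)ccc1O | target |
| 2 | (2S)-7-hydroxy-2-[4-(methoxymethoxy)-3-prenylphenyl]-8-prenylchroman-4-one | COCOc1ccc([C@@H]2CC(=O)c3ccc(O)c(CC=C(C)C)c3O2)cc1CC=C(C)C | intermediate |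
| 3 | ethyl (E)-5-[4-(methoxymethoxy)-3-prenylphenyl]-3-oxopent-4-enoate | CCOC(=O)CC(=O)/C=C/c1ccc(OCOC)c(CC=C(C)C)c1 | intermediate |
| 4 | 7-methyloct-6-en-1-yn-3-one | C#CC(=O)CCC=C(C)C | intermediate |
| 5 | 4-hydroxybenzaldehyde | O=Cc1ccc(O)cc1 | starting material |
| 6 | prenyl bromide | CC(C)=CCBr | starting material |
| 7 | 4-hydroxy-3-prenylbenzaldehyde | O=Cc1ccc(O)c(CC=C(C)C)c1 | intermediate |
| 8 | chloromethyl methyl ether | COCCl | starting material |
| 9 | 4-(methoxymethoxy)-3-prenylbenzaldehyde | COCOc1ccc(C=O)cc1CC=C(C)C | intermediate |
| 10 | malonic acid | OC(=O)CC(=O)O | starting material |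
| 11 | (E)-3-[4-(methoxymethoxy)-3-prenylphenyl]acrylic acid | COCOc1ccc(/C=C/C(=O)O)cc1CC=C(C)C | intermediate |
| 12 | 1,1'-carbonyldiimidazole | O=C(n1ccnc1)n1ccnc1 | starting material |
| 13 | potassium ethyl malonate | CCOC(=O)CC(=O)[O-].[K+] | starting material |
| 14 | 5-bromo-2-methylpent-2-ene | CC(C)=CCCBr | starting material |
| 15 | N,N-dimethylformamide | CN(C)C=O | starting material |
| 16 | 5-methylhex-4-enal | O=CCCC=C(C)C | intermediate |
| 17 | ethynylmagnesium bromide | C#C[Mg]Br | starting material |
| 18 | 7-methyloct-6-en-1-yn-3-ol | C#CC(O)CCC=C(C)C | intermediate |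
| 19 | (E)-1-(2,4-dihydroxy-3-prenylphenyl)-3-[4-(methoxymethoxy)-3-prenylphenyl]prop-2-en-1-one (formed in situ, not isolated) | CC(C)=CCc1c(O)ccc(C(=O)/C=C/c2ccc(OCOC)c(CC=C(C)C)c2)c1O | intermediate |

**Total steps:** 9.
**Longest linear sequence:** 6 steps (5 → 7 → 9 → 11 → 3 → 2 → 1, i.e. Steps 1, 2, 3, 4, 8, 9).

**Three steps most likely to fail**
1. **Step 8, benzannulation stage.** Aldol-mode closure onto the cinnamoyl ketone may beat ester closure. That path would give a 4-hydroxy-2-styrylbenzoate, and 4H-pyran or E-enone side products may also form.
   Fallback: abandon the de novo ring A. Prenylate commercial 2',4'-dihydroxyacetophenone at C3, condense it with aldehyde 9 (Claisen–Schmidt) to give chalcone 19, then run the same asymmetric cyclisation.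
2. **Step 8, enantioselective oxa-Michael stage.** The electron-rich 4-alkoxy chalcone cyclises slowly and reversibly, and background base-mediated cyclisation or ring-opening of the flavanone erodes ee.
   Fallback: cyclise 19 to racemic 2 with a mild base, then resolve by preparative chiral-phase HPLC. Alternatively, make C2 by Pd-catalysed asymmetric conjugate addition of an arylboronic acid to a preformed 7-OR-8-prenylchromone.
3. **Step 1, ortho-C-prenylation.** It may give O-prenylation, di-prenylation or low conversion.
   Fallback: start from commercial 3-bromo-4-hydroxybenzaldehyde, protect it as the MOM ether, and install the prenyl group by Pd-catalysed Negishi coupling with prenylzinc bromide, using a ligand that favours the linear product.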